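**Plan**
Numbering (daucane): C1 = methyl-bearing ring-fusion carbon; C2, C3 = the two cyclopentane CH2; C4 = isopropyl carbinol; C5 = ring-fusion CH; C6 = ester carbinol; C7 = CH2; C8 = methyl carbinol; C9=C10 = ring alkene.
Retrosynthesis: cut the C6 ester, then C4–isopropyl (to a C4 ketone), then excise C3 (cuts C2–C3 and C3–C4; cyclopentanone back to a cis-fused cyclobutanone C4/C2/C1/C5), then C4–C5 and C1–C2 (dichloroketene [2+2] on the C5=C1 bond of a cyclohepta-1,3-diene), then the C1–O bond and the two [4+3] bonds of an 8-oxabicyclo[3.2.1]octenone (2,5-dimethylfuran + oxyallyl cation).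
Forward: the seven-membered ring is made first (bridged, then opened to a dienone that already holds C6=O, C8(Me)–O and C9=C10), the four-membered ring is added, the five-membered ring arises from it by one-carbon enlargement, and the isopropyl group and the ester follow.
Enabling feature: in the cyclopentane, the oxygen-bearing C4 is flanked by ring-fusion C5 and by two contiguous unsubstituted CH2 (C3, C2) ending at quaternary C1; with C4 as a ketone, C3 is a one-carbon insert into the C4–C2 bond of a cyclobutanone whose four atoms are a ketene plus the C5=C1 alkene.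
Stereochemistry: absolute sense from chiral lithium amide desymmetrisation of the meso oxabicyclic ketone (C8); C6 by catalyst-controlled reduction cis to O8; C5 and quaternary C1 (cis fusion) by suprafacial ketene addition anti to the silylene-bridged oxygens; C4 by convex-face isopropyl addition.

Key step: step 8

Assumption: the (R,R)-lithium amide is taken to remove the exo proton next to the (S)-configured bridgehead of the meso ketone, as in related bicyclo[3.2.1]octan-3-one deprotonations; if the sense is the opposite, the (S,S)-amide is used and nothing else changes.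

**Route**

Step 1
Reactants: 1 2,5-dimethylfuran; 2 1,1,3,3-tetrabromoacetone
Product: 4 (1R,5S)-1,5-dimethyl-8-oxabicyclo[3.2.1]oct-6-en-3-one (meso), via dibromo cycloadduct 3 (not isolated)
Conditions: Zn–Ag couple, THF, −10 °C to rt; then Zn–Cu couple, NH4Cl, MeOH, rt
Reagents that add atoms: none
Why: Reductive [4+3] cycloaddition in which zinc turns 2 into a dibromo oxyallyl cation that adds across the furan 2,5-positions, followed by reductive debromination, gives the achiral bridged ketone that already contains the seven-membered carbocycle with both ring methyl groups.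

Step 2
Reactants: 4 (1R,5S)-1,5-dimethyl-8-oxabicyclo[3.2.1]oct-6-en-3-one
Product: 5 (1R,5R)-1,5-dimethyl-3-(trimethylsilyloxy)-8-oxabicyclo[3.2.1]octa-2,6-diene
Conditions: (R,R)-bis(1-phenylethyl)amine, n-BuLi, LiCl, Me3SiCl (in situ), THF, −100 °C
Reagents that add atoms: chlorotrimethylsilane C[Si](C)(C)Cl
Why: Enantiotopic-proton-selective deprotonation of a meso bicyclic ketone by a chiral lithium amide with internal silyl quench places the enol double bond next to the (S)-bridgehead, so that the other oxygen-bearing bridgehead becomes C8 with the required configuration.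

Step 3
Reactants: 5 (1R,5R)-1,5-dimethyl-3-(trimethylsilyloxy)-8-oxabicyclo[3.2.1]octa-2,6-diene
Product: 6 (6R)-3,6-dimethyl-6-(trimethylsilyloxy)cyclohepta-2,4-dien-1-one
Conditions: Me3SiOTf (0.1 equiv), CH2Cl2, −78 to −20 °C; Et3N quench
Reagents that add atoms: none
Why: Lewis-acid-triggered β-elimination, in which silylation of the bridging oxygen lets the enol silane expel the C1–O bond that is aligned with its π system and silyl transfer regenerates the catalyst, should open the bridge to the conjugated dienone and leave C8 as a tertiary silyl ether of fixed configuration.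

Step 4
Reactants: 6 (6R)-3,6-dimethyl-6-(trimethylsilyloxy)cyclohepta-2,4-dien-1-one
Product: 8 (1R,6S)-1,4-dimethylcyclohepta-2,4-diene-1,6-diol, via dienol trimethylsilyl ether 7 (not isolated)
Conditions: (R)-2-methyl-CBS-oxazaborolidine (0.2 equiv), BH3·SMe2, THF, −30 °C; MeOH quench; then K2CO3, MeOH, rt
Reagents that add atoms: none
Why: Corey–Bakshi–Shibata 1,2-reduction, with the dienyl arm as the large and the CH2 arm as the small substituent, should give the (S)-carbinol at C6 (cis to the C8 oxygen) under catalyst control, and methanolysis then frees the tertiary hydroxyl.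

Step 5
Reactants: 8 (1R,6S)-1,4-dimethylcyclohepta-2,4-diene-1,6-diol
Product: 9 (1R,6S)-8,8-di-tert-butyl-1,4-dimethyl-7,9-dioxa-8-silabicyclo[4.3.1]deca-2,4-diene
Conditions: t-Bu2Si(OTf)2, 2,6-lutidine, CH2Cl2, 0 °C
Reagents that add atoms: di-tert-butylsilyl bis(trifluoromethanesulfonate) CC(C)(C)[Si](OS(=O)(=O)C(F)(F)F)(OS(=O)(=O)C(F)(F)F)C(C)(C)C
Why: Silylene formation across a cis-1,3-diol under basic conditions avoids ionisation of the doubly allylic system, masks both hydroxyls with one robust group and covers the ring face that carries them.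

Step 6
Reactants: 9 (1R,6S)-8,8-di-tert-butyl-1,4-dimethyl-7,9-dioxa-8-silabicyclo[4.3.1]deca-2,4-diene
Product: 10 dichlorocyclobutanone cis-fused at C5–C1 (C=O on C5; CCl2 on C1; four-membered ring anti to the silylene oxygens)
Conditions: Cl3CCOCl, Zn–Cu couple, Et2O–DME, sonication, 15–25 °C
Reagents that add atoms: trichloroacetyl chloride ClC(=O)C(Cl)(Cl)Cl
Why: Ketene–alkene [2+2] cycloaddition of dichloroketene to a 1,3-diene should join the diene terminus C5 to the ketene carbonyl carbon and the methyl-bearing internal C1 (the better cation-stabilising end) to CCl2, suprafacially on the alkene (hence cis fusion) and on the face anti to the allylic C6 oxygen and the silylene bridge, which sets C5 and the quaternary C1.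

Step 7
Reactants: 10 dichlorocyclobutanone
Product: 11 cyclobutanone cis-fused at C5–C1 (C4=O on C5; C2H2 on C1)
Conditions: Zn–Cu couple, NH4Cl, MeOH, rt
Reagents that add atoms: none
Why: Reductive dechlorination through the zinc enolate removes both α-chlorines, leaves an unsubstituted α-CH2 (C2) and touches no stereocentre.

Step 8
Reactants: 11 cyclobutanone
Product: 13 (3aS,4S,6R,8aS)-4,6-[(di-tert-butylsilanediyl)bis(oxy)]-6,8a-dimethyl-2,3a,4,5,6,8a-hexahydroazulen-3(1H)-one, via trimethylsilyl enol ether 12 (not isolated)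
Conditions: Me3SiCHN2 (1.3 equiv), Sc(OTf)3 (0.1 equiv), CH2Cl2, −78 to 0 °C; then 1 M HCl, THF, 0 °C
Reagents that add atoms: (trimethylsilyl)diazomethane C[Si](C)(C)C=[N+]=[N-]
Why: Sc(OTf)3 activates the strained C4 carbonyl, the diazo carbon (the future C3) adds to it from the convex face, and in the resulting diazonium adduct the C2 methylene, antiperiplanar to the C–N2 bond, shifts from C4 to C3 as N2 leaves, which forms the C2–C3 bond; the first-formed α-silyl ketone passes by a carbon-to-oxygen silyl shift into enol silane 12, which is hydrolysed on work-up. The closest known reaction type is the Tiffeneau–Demjanov-type Lewis-acid-catalysed homologation of cyclobutanones with trimethylsilyldiazomethane. The cyclopentane is closed not by an exo or endo attack but by a 1,2-alkyl shift (one-carbon enlargement of the four-membered ring), driven by relief of cyclobutanone strain. No stereocentre is created: C1 and C5 keep the cis relationship fixed by the cycloaddition, because the migrating carbon is an unsubstituted CH2 and the C5–C4 and C1–C2 bonds are never broken. The step needs migration of C2 and not of C5, which is the usual course for the less substituted α-carbon in this homologation (the Me3Si group stays away from the branched C5, which puts C2 anti to the leaving N2) and is reinforced by the inductive deactivation of C5 by the C6 oxygen. Over-homologation should be checked because the product leaves the catalytic cycle as an enol silane.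

Step 9
Reactants: 13 cyclopentanone
Product: 14 (3R,3aS,4S,6R,8aS)-4,6-[(di-tert-butylsilanediyl)bis(oxy)]-6,8a-dimethyl-3-(propan-2-yl)-1,2,3,3a,4,5,6,8a-octahydroazulen-3-ol
Conditions: i-PrMgCl, CeCl3 (anhydrous), THF, −78 to 0 °C
Reagents that add atoms: isopropylmagnesium chloride CC(C)[Mg]Cl
Why: Organocerium 1,2-addition, which suppresses enolisation and β-hydride reduction of the hindered ketone, should occur from the convex face of the cis-fused bicycle (syn to H5, anti to the C5–C6 bond) and so place the isopropyl group on the face of H5 and the angular methyl and the new hydroxyl on the face of the seven-membered ring, as required at C4.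

Step 10
Reactants: 14 silylene-protected tertiary alcohol
Product: 15 (3R,3aS,4S,6R,8aS)-6,8a-dimethyl-3-(propan-2-yl)-1,2,3,3a,4,5,6,8a-octahydroazulene-3,4,6-triol
Conditions: HF·pyridine, pyridine, THF, 0 °C to rt
Reagents that add atoms: none
Why: Fluoride cleavage of the silylene under pyridine-buffered conditions that spare the tertiary allylic alcohol frees the C6 and C8 hydroxyls.

Step 11
Reactants: 15 triol; 16 4-acetoxybenzoyl chloride
Product: 17 [(3R,3aS,4S,6R,8aS)-3,6-dihydroxy-6,8a-dimethyl-3-(propan-2-yl)-1,2,3,3a,4,5,6,8a-octahydroazulen-4-yl] 4-acetoxybenzoate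
Conditions: pyridine, DMAP (0.2 equiv), CH2Cl2, 0 °C to rt
Reagents that add atoms: none
Why: DMAP-catalysed acylation should select the single secondary hydroxyl (C6) over the two tertiary ones (C4, C8) on steric grounds and proceeds with retention at C6.

Step 12
Reactants: 17 acetate-protected ester
Product: 18 [(3R,3aS,4S,6R,8aS)-3,6-dihydroxy-6,8a-dimethyl-3-(propan-2-yl)-1,2,3,3a,4,5,6,8a-octahydroazulen-4-yl] 4-hydroxybenzoate (target)
Conditions: K2CO3 (0.2 equiv), MeOH, 0 °C
Reagents that add atoms: none
Why: Methanolysis of the aryl acetate (phenoxide leaving group) should be much faster than that of the hindered secondary benzoate and unveils the phenol.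

**Compound list**
1 | 2,5-dimethylfuran | Cc1ccc(C)o1 | starting material
2 | 1,1,3,3-tetrabromoacetone | BrC(Br)C(=O)C(Br)Br | starting material
3 | 2,4-dibromo-1,5-dimethyl-8-oxabicyclo[3.2.1]oct-6-en-3-one (epimers at the CHBr carbons) | C[C@]12C=C[C@](C)(O1)C(Br)C(=O)C2Br | intermediate
4 | (1R,5S)-1,5-dimethyl-8-oxabicyclo[3.2.1]oct-6-en-3-one (meso) | C[C@]12C=C[C@](C)(O1)CC(=O)C2 | intermediate
5 | (1R,5R)-1,5-dimethyl-3-(trimethylsilyloxy)-8-oxabicyclo[3.2.1]octa-2,6-diene | C[C@]12C=C[C@](C)(O1)CC(O[Si](C)(C)C)=C2 | intermediate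
6 | (6R)-3,6-dimethyl-6-(trimethylsilyloxy)cyclohepta-2,4-dien-1-one | CC1=CC(=O)C[C@@](C)(O[Si](C)(C)C)C=C1 | intermediate
7 | (1S,6R)-3,6-dimethyl-6-(trimethylsilyloxy)cyclohepta-2,4-dien-1-ol | CC1=C[C@@H](O)C[C@@](C)(O[Si](C)(C)C)C=C1 | intermediate
8 | (1R,6S)-1,4-dimethylcyclohepta-2,4-diene-1,6-diol (cis-diol) | CC1=C[C@@H](O)C[C@@](C)(O)C=C1 | intermediate
9 | (1R,6S)-8,8-di-tert-butyl-1,4-dimethyl-7,9-dioxa-8-silabicyclo[4.3.1]deca-2,4-diene | CC1=C[C@@H](O2)C[C@@](C)(O[Si]2(C(C)(C)C)C(C)(C)C)C=C1 | intermediate
10 | dichlorocyclobutanone cis-fused at C5–C1 of the silylene-bridged cycloheptene (C=O on C5, CCl2 on C1, anti to the silylene oxygens) | O=C1C(Cl)(Cl)[C@@]2(C)C=C[C@](C)(O[Si]3(C(C)(C)C)C(C)(C)C)C[C@H](O3)[C@@H]12 | intermediate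
11 | the corresponding cyclobutanone (C4=O on C5, C2H2 on C1) | O=C1C[C@@]2(C)C=C[C@](C)(O[Si]3(C(C)(C)C)C(C)(C)C)C[C@H](O3)[C@@H]12 | intermediate
12 | trimethylsilyl enol ether (C4(OSiMe3)=C3) of cyclopentanone 13 | C[Si](C)(C)OC1=CC[C@@]2(C)C=C[C@](C)(O[Si]3(C(C)(C)C)C(C)(C)C)C[C@H](O3)[C@@H]12 | intermediate
13 | (3aS,4S,6R,8aS)-4,6-[(di-tert-butylsilanediyl)bis(oxy)]-6,8a-dimethyl-2,3a,4,5,6,8a-hexahydroazulen-3(1H)-one | O=C1CC[C@@]2(C)C=C[C@](C)(O[Si]3(C(C)(C)C)C(C)(C)C)C[C@H](O3)[C@@H]12 | intermediate
14 | (3R,3aS,4S,6R,8aS)-4,6-[(di-tert-butylsilanediyl)bis(oxy)]-6,8a-dimethyl-3-(propan-2-yl)-1,2,3,3a,4,5,6,8a-octahydroazulen-3-ol | CC(C)[C@]1(O)CC[C@@]2(C)C=C[C@](C)(O[Si]3(C(C)(C)C)C(C)(C)C)C[C@H](O3)[C@@H]12 | intermediate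
15 | (3R,3aS,4S,6R,8aS)-6,8a-dimethyl-3-(propan-2-yl)-1,2,3,3a,4,5,6,8a-octahydroazulene-3,4,6-triol | CC(C)[C@]1(O)CC[C@@]2(C)C=C[C@](C)(O)C[C@H](O)[C@@H]12 | intermediate
16 | 4-acetoxybenzoyl chloride | CC(=O)Oc1ccc(cc1)C(Cl)=O | starting material
17 | [(3R,3aS,4S,6R,8aS)-3,6-dihydroxy-6,8a-dimethyl-3-(propan-2-yl)-1,2,3,3a,4,5,6,8a-octahydroazulen-4-yl] 4-acetoxybenzoate | CC(C)[C@]1(O)CC[C@@]2(C)C=C[C@](C)(O)C[C@H](OC(=O)c3ccc(OC(C)=O)cc3)[C@@H]12 | intermediate
18 | [(3R,3aS,4S,6R,8aS)-3,6-dihydroxy-6,8a-dimethyl-3-(propan-2-yl)-1,2,3,3a,4,5,6,8a-octahydroazulen-4-yl] 4-hydroxybenzoate | CC(C)[C@]1(O)CC[C@@]2(C)C=C[C@](C)(O)C[C@H](OC(=O)c3ccc(O)cc3)[C@@H]12 | target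

**Step count and risks**
Total step count: 12. Longest linear sequence: 12 steps (from 1 and 2 to 18; 16 is a commercial acylating agent).

Steps most likely to fail:

Step 8 – migration of the wrong α-carbon (C5 instead of C2) or incomplete regiocontrol in the ring enlargement. The fallback fixes the position of the new carbon by enolate chemistry instead of by migratory aptitude. It sets out from 11: kinetic deprotonation at the less hindered C2 (LDA, THF, −78 °C) and trapping with monomeric formaldehyde should give the 2-(hydroxymethyl)cyclobutanone F1. I2, PPh3 and imidazole convert it into the 2-(iodomethyl)cyclobutanone F2. Bu3SnH and AIBN in benzene at 80 °C then bring about a Dowd–Beckwith radical ring expansion: the primary radical adds to the C4 carbonyl, the strained alkoxy radical fragments at the C4–C2 bond, and the C2 radical is reduced. The route is rejoined at 13.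

Step 9 – enolisation, β-hydride reduction or poor facial selectivity with the branched nucleophile. The fallback sets out from 13 and uses an sp2 nucleophile followed by directed reduction. 2-Propenylmagnesium bromide with CeCl3 should give the isopropenyl carbinol F3. Hydroxyl-directed hydrogenation with [Ir(cod)(PCy3)(py)]PF6 under H2 in CH2Cl2 should then reduce only the isopropenyl alkene, because the C4 hydroxyl is the only free one and the C9=C10 alkene lies between two fully substituted carbons with O8 silylated. The route is rejoined at 14.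

Step 4 – poor facial selectivity of hydride delivery if the ring bias opposes the catalyst. The fallback sets the C6 centre by directed reduction and inversion and sets out from 6. Buffered desilylation (TBAF, AcOH, THF, 0 °C) gives the hydroxy dienone F4. Evans–Saksena reduction (Me4NBH(OAc)3, MeCN–AcOH, −20 °C) delivers hydride internally from the C8 oxygen and should give the trans-diol F5. Mitsunobu inversion of the secondary carbinol (4-nitrobenzoic acid, PPh3, DIAD; the tertiary hydroxyl is inert) gives the cis-configured 4-nitrobenzoate F6, and K2CO3 in MeOH returns the route to 8.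

Further compounds
F1 | step 8 | 2-(hydroxymethyl) derivative of cyclobutanone 11 (CH2OH on C2, configuration at C2 immaterial) | O=C1C(CO)[C@@]2(C)C=C[C@](C)(O[Si]3(C(C)(C)C)C(C)(C)C)C[C@H](O3)[C@@H]12
F2 | step 8 | 2-(iodomethyl) derivative of cyclobutanone 11 | O=C1C(CI)[C@@]2(C)C=C[C@](C)(O[Si]3(C(C)(C)C)C(C)(C)C)C[C@H](O3)[C@@H]12
F3 | step 9 | isopropenyl carbinol (prop-1-en-2-yl in place of the isopropyl group of 14) | C=C(C)[C@]1(O)CC[C@@]2(C)C=C[C@](C)(O[Si]3(C(C)(C)C)C(C)(C)C)C[C@H](O3)[C@@H]12
F4 | step 4 | (6R)-6-hydroxy-3,6-dimethylcyclohepta-2,4-dien-1-one | CC1=CC(=O)C[C@@](C)(O)C=C1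
F5 | step 4 | (1R,6R)-1,4-dimethylcyclohepta-2,4-diene-1,6-diol (trans-diol) | CC1=C[C@H](O)C[C@@](C)(O)C=C1
F6 | step 4 | (1S,6R)-6-hydroxy-3,6-dimethylcyclohepta-2,4-dien-1-yl 4-nitrobenzoate (cis) | CC1=C[C@@H](OC(=O)c2ccc(cc2)[N+](=O)[O-])C[C@@](C)(O)C=C1
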